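Late in the winter run, between 4.00 h and 6.00 h, product grew at 0.00609 M h⁻¹, and I had to decide whether the next flask needed more precatalyst than 0.001 mol%.

| flask | solid substrate | precatalyst | remark |
|---|---|---|---|
| autumn | 0.058 M | 6.7 × 10⁻⁴ mol% | run made earlier |
| winter | 0.058 M | 0.0015 mol% | run made earlier |
| dawn | 0.087 M | 0.001 mol% | run made earlier |
| flask | 0.058 M | 0.001 mol% |  |

| run | time / h | product / % | solid substrate / % |
|---|---|---|---|
| autumn | 0.333 | 1 | 97 |
| autumn | 1.00 | 3 | 91 |
| autumn | 1.50 | 3 | 83 |
| autumn | 2.50 | 12 | 73 |
| autumn | 4.00 | 28 | 57 |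
| autumn | 5.00 | 38 | 50 |
| autumn | 6.00 | 45 | 36 |
| winter | 0.500 | 0 | 95 |
| winter | 0.667 | 0 | 88 |
| winter | 1.00 | 1 | 91 |
| winter | 1.50 | 6 | 83 |
| winter | 2.50 | 15 | 70 |
| winter | 4.00 | 35 | 57 |
| winter | 6.00 | 56 | 37 |
| dawn | 0.500 | 1 | 94 |
| dawn | 0.833 | 0 | 92 |
| dawn | 1.50 | 5 | 90 |
| dawn | 3.00 | 14 | 77 |
| dawn | 6.00 | 36 | 55 |

(readings scatter by 1.5 percentage points)

- as a solid, counted per litre of solution: solid substrate
- the numbers in the tables scatter by 1.5 percentage points (one standard deviation)
- at the start none of the solid substrate is in solution
- what has only dissolved of solid substrate counts as not reacted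

- factor on the rate of making product when 50% of the solid substrate are converted (what has only dissolved counts as not reacted) if precatalyst is charged twice over
- factor on the rate when 50% of the solid substrate are converted (what has only dissolved counts as not reacted) if precatalyst is charged at 1.0 × 10⁻⁴ mol% instead

I replaced each curve of solid substrate by its mean, the amount lost by the last reading divided by that time. This gave 0.00619 M h⁻¹ in autumn, 0.00609 M h⁻¹ in winter and 0.00652 M h⁻¹ in dawn. Their average, 0.00627 M h⁻¹, I called the dissolving pace: the mean amount of solid substrate leaving the solid per litre and hour. The mean hid little, since the autumn run had already lost solid at 0.00626 M h⁻¹ by 2.50 h.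

Late product in the dawn run, at the flask's loading, grew at 0.00638 M h⁻¹, close to that pace, so I took dissolving as the rate-limiting step there. The autumn run, with less precatalyst, read 0.00493 M h⁻¹ between 4.00 h and 6.00 h, but that figure rests on two readings that each scatter by 1.5 percentage points, and the winter run, with more precatalyst, also read below the pace, so I drew no effect of precatalyst from the gap. I therefore left the loading alone and expected a factor near 1 from charging it twice over. For 1.0 × 10⁻⁴ mol%, lower than any run, I committed to no number. The forecast gave 1 and 0.48, saying “the rate is dissolution-limited”.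

The simulation gave 1.05 and 0.693.

    starting material + enzyme → product + enzyme, rate k1*[starting material]^2*[enzyme]/(1 + ([starting material]/Kh1)^2) (0.0610 M, k = 1.00 × 10⁵ L² mol⁻² s⁻¹)
    solid substrate ⇌ starting material, rate k2*(cs2 - [starting material]) while solid is left; crystals form when [starting material] > cs2 (solubility = 37.0 mM, k = 0.00340 min⁻¹)
    precatalyst → enzyme (k = 0.00470 min⁻¹)

In the flask, solid substrate dissolved while precatalyst turned into enzyme, which stood at 24.6% at 1.00 h and 75.6% at 5.00 h. By then solid substrate stood at 46.5%, and the dissolving pace reckons 46.0%. Product was being made at 0.00652 M h⁻¹ when half was converted at 5.68 h, and solid substrate read 0% by 10.0 h. With precatalyst at 1.0 × 10⁻⁴ mol%, the same point came at 0.00452 M h⁻¹, slower than the dissolving pace of 0.00627 M h⁻¹.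

(All runs come from a simulation for substances that don't exist; scatter was added.)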